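(The rate constants are invented, and the outcome is calculated.)

The constants below are quoted at 60 °C, but your flasks stand at other temperatures too, so the first job is to move the constant of target loss.

| setting | red | ochre | teal | blue |
|---|---|---|---|---|
| starting material | 0.80 M | 0.80 M | 0.80 M | 0.80 M |
| second substrate | 2.00 equiv | 2.00 equiv | 2.00 equiv | 2.00 equiv |
| free catalyst | 0.2 mol% | 0.2 mol% | 0.2 mol% | 0.2 mol% |
| time | 8.0 d | 8.0 d | 8.0 d | 8.0 d |
| remark | at 40 °C until 6.0 d, from then on at 80 °C |  |  |  |
| temperature |  | 40 °C | 60 °C | 80 °C |

    starting material + free catalyst ⇌ catalyst intermediate A (K1 = 2.0 M⁻¹, k1 = 0.0037 M⁻¹ s⁻¹, Ea1 = 67.0 kJ mol⁻¹, ΔH1 = −2.00 kJ mol⁻¹)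
    catalyst intermediate A → free catalyst + target (k2 = 0.11 s⁻¹, Ea2 = 89.0 kJ mol⁻¹)
    second substrate + free catalyst ⇌ catalyst intermediate B (K3 = 0.72 M⁻¹, k3 = 0.0091 M⁻¹ s⁻¹, Ea3 = 74.0 kJ mol⁻¹, ΔH3 = −21.0 kJ mol⁻¹)
    catalyst intermediate B → free catalyst + second product (k4 = 0.0025 s⁻¹, Ea4 = 95.0 kJ mol⁻¹)
    target → over-reaction product (k5 = 1.5 × 10⁻⁵ s⁻¹, Ea5 = 114 kJ mol⁻¹)
    second substrate + free catalyst → spent catalyst (k6 = 1.5 × 10⁻⁶ M⁻¹ s⁻¹, Ea6 = 86.0 kJ mol⁻¹)
    2 second substrate → self-condensation product (k7 = 5.1 × 10⁻⁶ M⁻¹ s⁻¹, Ea7 = 99.0 kJ mol⁻¹)
    (constants at 60 °C)

- a step written with two of one species runs at k times the square of its concentration and takes two of it each time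
- constants are those at 60 °C; use the activation energies and enthalpies for any other temperature

- which flask leads in amount of target, in percent of the starting material charged ("all alike" within 1.5 percentage points) (red / ochre / teal / blue / all alike)
- how much target is there at the end, in percent of the starting material charged: red
- how much target is there at the end, in percent of the starting material charged: ochre
- how much target is there at the end, in percent of the starting material charged: teal
- how much target is there at the end, in percent of the starting material charged: blue

1. Look at the step from target to over-reaction product. It has the highest activation energy on the board, and it needs no catalyst. Moved to 40 °C its constant is 1.08 × 10⁻⁶ s⁻¹, and moved to 80 °C it is 1.54 × 10⁻⁴ s⁻¹.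

2. Multiply by the time of the run. Ochre gets 0.748. Call this N, the loss number: the constant of target loss at the flask's temperature times its time, or how many target lifetimes fit into the run. It is a Damköhler number. Teal gets 10.4 and blue gets 107.

3. What does N mean? If target is made at a steady pace and lost first-order, the share of it still there at the end is one minus e to the minus N, divided by N. That gives 70.4% for ochre, 9.64% for teal and 0.938% for blue.

4. Now read the outcome. Grant teal full conversion at that steady pace, and ochre still leads once it has converted 13.7% of its starting material. Red spends its last 2.00 d at 80 °C, a loss number of 26.7, far larger than ochre's, so what it built cold shrinks to hardly any of itself.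

5. Is one number enough? No. N gives the share kept, not the amount made. At the same N, target made early in a run also keeps less than the steady share. So I commit to ochre, with target at 70.4% of whatever ochre converts.

The forecast names ochre, with 0.7% in red, 23.5% in ochre, 1.9% in teal and <0.001% in blue. Its ground for the hot flasks is that “the target sits at a small steady-state level against its formation”.

The flasks give 0.440% in red, 23.6% in ochre, 2.23% in teal and 0% in blue, so ochre leads, as the forecast said. Ochre ends with 33.6% of its starting material converted and 66.4% still standing as starting material. Put the loss number to work on that conversion: the steady-pace share 70.4% of 33.6% is 23.7% of target.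

Take the flask like red read at 50 h, still at 40 °C. Its loss number is 0.195, so at a steady pace it keeps 90.9%, and on 8.80% converted that gives 7.99% of target. The computed flask holds 7.99%.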